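Ring A is cut at C1–C2, the bond that links the angular carbon C10 to the carbinol carbon C2. Ring B is built first: a Johnson–Claisen rearrangement relays an easily set carbinol stereocentre to C5, and a copper-catalysed vinyl addition anti to the C5 arm creates quaternary C10. The key step, ring-closing metathesis of the C10 vinyl and C4 allyl groups, closes ring A last as a trans-fused Δ1-cyclohexene. Its precursor is a monocyclic triene whose enol silyl ether stores the C8 ketone. The new olefin, hemmed in by C10 and the β-axial C20, later takes the 2α-hydroxyl by hydroboration, and the ring steers C4 methylation.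

Key step: step 6

Remark: atom labels C1–C20 follow the labdane numbering of the target (ring A = C1–C5 and C10; ring B = C5–C10; C17 = exocyclic CH2; C18 = 4α-CH3; C19 = 4β-carboxyl; C20 = CH3 on C10); α is the face of H-5, and the absolute configuration is the one encoded in the target SMILES.

Step 1
Reactants: 1 2-methylcyclohex-2-en-1-one
Product: 2 (1S)-2-methylcyclohex-2-en-1-ol
Conditions: (R)-2-methyl-CBS-oxazaborolidine (10 mol %), BH3·SMe2, THF, −20 °C; MeOH quench
Reagents that add atoms: none
Why: Corey–Bakshi–Shibata reduction, in which the oxazaborolidine–borane complex binds the ketone with the trisubstituted alkenyl side as the large group and delivers hydride to one carbonyl face, which should give the S allylic alcohol.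

Step 2
Reactants: 2 (1S)-2-methylcyclohex-2-en-1-ol; 3 trimethyl orthoacetate
Product: 5 methyl 2-[(1S)-2-methylcyclohex-2-en-1-yl]acetate, via ketene acetal 4 (not isolated)
Conditions: MeC(OMe)3 (excess), EtCO2H (cat.), xylene, 140 °C, MeOH distilled off
Reagents that add atoms: none
Why: Johnson–Claisen rearrangement, whose suprafacial [3,3] shift relays the C9–O stereocentre to C5 (the new C5–C4 bond forms on the face that carried oxygen) and moves the olefin to C9=C10.

Step 3
Reactants: 5 methyl 2-[(1S)-2-methylcyclohex-2-en-1-yl]acetate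
Product: 6 methyl 2-[(1S)-2-methyl-4-oxocyclohex-2-en-1-yl]acetate
Conditions: Rh2(C6H10NO)4 (dirhodium tetracaprolactamate, 1 mol %), t-BuOOH (5 equiv), K2CO3, CH2Cl2, rt
Reagents that add atoms: tert-butyl hydroperoxide, CC(C)(C)OO
Why: Dirhodium-catalysed allylic oxidation with tert-butyl hydroperoxide, in which the peroxyl radical abstracts hydrogen from the ring CH2 next to the CH= terminus (C8), the least hindered allylic site, and the mixed peroxide collapses to the conjugated enone without touching C5.

Step 4
Reactants: 6 methyl 2-[(1S)-2-methyl-4-oxocyclohex-2-en-1-yl]acetate; 7 vinylmagnesium bromide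
Product: 8 methyl 2-[(1S,2S)-4-{[tert-butyl(dimethyl)silyl]oxy}-2-ethenyl-2-methylcyclohex-3-en-1-yl]acetate
Conditions: CH2=CHMgBr, CuBr·SMe2 (20 mol %), HMPA, t-BuMe2SiCl, THF, −78 to −40 °C; Et3N, aq NaHCO3
Reagents that add atoms: tert-butyl(chloro)dimethylsilane, CC(C)(C)[Si](C)(C)Cl
Why: Copper-catalysed, chlorosilane-assisted conjugate addition of a vinyl Grignard reagent, which delivers vinyl to C10 anti to the C5 acetate arm of the 4-substituted enone (C20 cis and vinyl trans to the arm) and silylates the enolate on oxygen so that C8=C9 is stored regiospecifically.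

Step 5
Reactants: 8 methyl 2-[(1S,2S)-4-{[tert-butyl(dimethyl)silyl]oxy}-2-ethenyl-2-methylcyclohex-3-en-1-yl]acetate; 9 allyl bromide
Product: 11 methyl 2-[(1S,2S)-4-{[tert-butyl(dimethyl)silyl]oxy}-2-ethenyl-2-methylcyclohex-3-en-1-yl]pent-4-enoate (both epimers at C4), via lithium enolate 10 (not isolated)
Conditions: LiN(iPr)2, THF, −78 °C; then allyl bromide, −78 to 0 °C
Reagents that add atoms: none
Why: Ester enolate alkylation (SN2 on an allylic bromide), in which only the CH2 next to the ester is acidic, the enol silyl ether tolerates the amide base, and the configuration created at C4 is immaterial because this carbon is planarised again in step 7.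

Step 6
Reactants: 11 methyl 2-[(1S,2S)-4-{[tert-butyl(dimethyl)silyl]oxy}-2-ethenyl-2-methylcyclohex-3-en-1-yl]pent-4-enoate
Product: 12 methyl (4aS,8aS)-6-{[tert-butyl(dimethyl)silyl]oxy}-4a-methyl-1,2,4a,7,8,8a-hexahydronaphthalene-1-carboxylate (both epimers at C4)
Conditions: second-generation Grubbs catalyst, RuCl2(=CHPh)(PCy3)(H2IMes) (5 mol %), CH2Cl2, 40 °C
Reagents that add atoms: none
Why: Ring-closing olefin metathesis: the ruthenium alkylidene loads on the unhindered allyl terminus, then undergoes intramolecular [2+2] cycloaddition and cycloreversion with the C10 vinyl group through a ruthenacyclobutane, releasing ethene. The closest known reaction type is the closure of 1,7-dienes bearing an allylic quaternary carbon to cyclohexenes with second-generation ruthenium catalysts. Ring A is closed as a six-membered ring by forming the endocyclic C1=C2 double bond between the carbon on C10 and the carbon two atoms from C4. No stereocentre is created; the trans ring fusion is inherited from C5 and C10, whose vinyl and C4-bearing arms are trans and can both sit equatorial on ring B, so both C4 epimers can close. The step needs chemoselectivity for the two monosubstituted alkenes over the C8=C9 enol silyl ether, which the trisubstituted, oxygen-bearing and neopentyl character of that olefin secures, and loss of ethene drives it.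

Step 7
Reactants: 12 methyl (4aS,8aS)-6-{[tert-butyl(dimethyl)silyl]oxy}-4a-methyl-1,2,4a,7,8,8a-hexahydronaphthalene-1-carboxylate
Product: 14 methyl (1S,4aS,8aR)-6-{[tert-butyl(dimethyl)silyl]oxy}-1,4a-dimethyl-1,2,4a,7,8,8a-hexahydronaphthalene-1-carboxylate (4α-CH3 and 4β-CO2CH3), via lithium enolate 13 (not isolated)
Conditions: LiN(iPr)2, THF/DMPU, −78 °C; then MeI, −78 to −20 °C
Reagents that add atoms: iodomethane, CI
Why: Alkylation of an exocyclic ester enolate, in which the β face of C4 is blocked by the pseudo-axial C20 methyl on C10 (1,3-diaxial relation), so iodomethane should enter from the α face and leave the ester β (axial), both C4 epimers of 12 converging on one enolate.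

Step 8
Reactants: 14 methyl (1S,4aS,8aR)-6-{[tert-butyl(dimethyl)silyl]oxy}-1,4a-dimethyl-1,2,4a,7,8,8a-hexahydronaphthalene-1-carboxylate
Product: 16 methyl (1S,3R,4aS,8aR)-6-{[tert-butyl(dimethyl)silyl]oxy}-3-hydroxy-1,4a-dimethyl-1,2,3,4,4a,7,8,8a-octahydronaphthalene-1-carboxylate (2α-OH), via 2α-borane 15 (not isolated)
Conditions: BH3·THF (1.1 equiv), THF, 0 °C; then aq NaOH, H2O2, 0 °C
Reagents that add atoms: hydrogen peroxide, OO
Why: Hydroboration–oxidation, in which borane adds syn from the α face, away from C20 and the C19 ester, with boron on C2 rather than the neopentyl C1, and oxidation with retention gives the equatorial 2α-alcohol, the enol silyl ether reacting more slowly because boron would have to bond to the neopentyl C9.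

Step 9
Reactants: 16 methyl (1S,3R,4aS,8aR)-6-{[tert-butyl(dimethyl)silyl]oxy}-3-hydroxy-1,4a-dimethyl-1,2,3,4,4a,7,8,8a-octahydronaphthalene-1-carboxylate; 17 methyl vinyl ketone
Product: 18 methyl 2α-hydroxy-8,13-dioxo-14,15,17-trinorlabdan-19-oate (both C9 epimers)
Conditions: BF3·OEt2, i-PrOH, CH2Cl2/MeNO2, −78 to −20 °C
Reagents that add atoms: none
Why: Mukaiyama–Michael addition promoted by BF3·OEt2 with an alcohol as proton source and silyl acceptor, in which the enol silyl ether attacks the activated enone through C9 only, placing the 3-oxobutyl chain next to C10 and releasing the C8 ketone, the C9 configuration being settled in step 10.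

Step 10
Reactants: 18 methyl 2α-hydroxy-8,13-dioxo-14,15,17-trinorlabdan-19-oate; 19 trimethyl phosphonoacetate
Product: 21 dimethyl (13E)-2α-hydroxy-8-oxo-17-norlabd-13-ene-15,19-dioate (9α-H), via C9-epimeric enoate 20 (not isolated)
Conditions: NaH, (MeO)2P(O)CH2CO2Me, THF, 0 °C to rt; then NaOCH3 (cat.), MeOH, rt; chromatography
Reagents that add atoms: none
Why: Horner–Wadsworth–Emmons olefination followed by base equilibration, in which the phosphonate anion reacts with the unhindered methyl ketone rather than the flanked C8 ketone and should give mainly the E-enoate, and methoxide then epimerises C9, α to the C8 ketone, toward the equatorial side chain (9α-H).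

Step 11
Reactants: 21 dimethyl (13E)-2α-hydroxy-8-oxo-17-norlabd-13-ene-15,19-dioate (9α-H)
Product: 22 dimethyl (13E)-2α-hydroxylabda-8(17),13-diene-15,19-dioate
Conditions: Ph3PCH3Br, KOC(CH3)3 (excess), THF, rt to 60 °C
Reagents that add atoms: methyltriphenylphosphonium bromide, C[P+](c1ccccc1)(c1ccccc1)c1ccccc1.[Br-]
Why: Wittig methylenation, in which the unstabilised ylide converts the C8 ketone into the exocyclic C8=C17 olefin, after which C9 can no longer epimerise, the esters and the β,β-disubstituted enoate being inert to the ylide.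

Step 12
Reactants: 22 dimethyl (13E)-2α-hydroxylabda-8(17),13-diene-15,19-dioate
Product: 23 (13E)-2α-hydroxylabda-8(17),13-diene-15,19-dioic acid (hypoxyterpoid A)
Conditions: LiSCH2CH2CH3 (excess), HMPA, rt; then aq HCl to pH 3
Reagents that add atoms: none
Why: Nucleophilic ester demethylation (SN2 of thiolate at the O-methyl carbon), which cleaves the unhindered C15 ester and the hindered axial C19 ester alike without attack at the carbonyl groups and without strong base that could move the double bonds.

Compound list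

1 | 2-methylcyclohex-2-en-1-one | CC1=CCCCC1=O | starting material
2 | (1S)-2-methylcyclohex-2-en-1-ol | O[C@H]1CCCC=C1C | intermediate
3 | trimethyl orthoacetate | COC(C)(OC)OC | starting material
4 | 1-methoxy-1-{[(1S)-2-methylcyclohex-2-en-1-yl]oxy}ethene (ketene acetal) | C=C(OC)O[C@H]1CCCC=C1C | intermediate
5 | methyl 2-[(1S)-2-methylcyclohex-2-en-1-yl]acetate | COC(=O)C[C@@H]1CCCC=C1C | intermediate
6 | methyl 2-[(1S)-2-methyl-4-oxocyclohex-2-en-1-yl]acetate | COC(=O)C[C@@H]1CCC(=O)C=C1C | intermediate
7 | vinylmagnesium bromide | C=C[Mg]Br | starting material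
8 | methyl 2-[(1S,2S)-4-{[tert-butyl(dimethyl)silyl]oxy}-2-ethenyl-2-methylcyclohex-3-en-1-yl]acetate | COC(=O)C[C@@H]1CCC(O[Si](C)(C)C(C)(C)C)=C[C@@]1(C)C=C | intermediate
9 | allyl bromide | C=CCBr | starting material
10 | lithium enolate of 8 | COC(O[Li])=C[C@@H]1CCC(O[Si](C)(C)C(C)(C)C)=C[C@@]1(C)C=C | intermediate
11 | methyl 2-[(1S,2S)-4-{[tert-butyl(dimethyl)silyl]oxy}-2-ethenyl-2-methylcyclohex-3-en-1-yl]pent-4-enoate (both epimers at C4) | COC(=O)C(CC=C)[C@@H]1CCC(O[Si](C)(C)C(C)(C)C)=C[C@@]1(C)C=C | intermediate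
12 | methyl (4aS,8aS)-6-{[tert-butyl(dimethyl)silyl]oxy}-4a-methyl-1,2,4a,7,8,8a-hexahydronaphthalene-1-carboxylate (both epimers at C4; 5α-H, 10β-CH3) | CC(C)(C)[Si](C)(C)OC1=C[C@@]2(C)C=CCC(C(=O)OC)[C@@H]2CC1 | intermediate
13 | lithium enolate of 12 | CC(C)(C)[Si](C)(C)OC1=C[C@@]2(C)C=CCC(=C(OC)O[Li])[C@@H]2CC1 | intermediate
14 | methyl (1S,4aS,8aR)-6-{[tert-butyl(dimethyl)silyl]oxy}-1,4a-dimethyl-1,2,4a,7,8,8a-hexahydronaphthalene-1-carboxylate (4α-CH3, 4β-CO2CH3) | CC(C)(C)[Si](C)(C)OC1=C[C@@]2(C)C=CC[C@](C)(C(=O)OC)[C@@H]2CC1 | intermediate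
15 | 2α-boryl derivative of 14 (C2–BH2, H added at C1) | CC(C)(C)[Si](C)(C)OC1=C[C@@]2(C)C[C@@H](B)C[C@](C)(C(=O)OC)[C@@H]2CC1 | intermediate
16 | methyl (1S,3R,4aS,8aR)-6-{[tert-butyl(dimethyl)silyl]oxy}-3-hydroxy-1,4a-dimethyl-1,2,3,4,4a,7,8,8a-octahydronaphthalene-1-carboxylate (2α-OH) | CC(C)(C)[Si](C)(C)OC1=C[C@@]2(C)C[C@@H](O)C[C@](C)(C(=O)OC)[C@@H]2CC1 | intermediate
17 | methyl vinyl ketone | C=CC(C)=O | starting material
18 | methyl 2α-hydroxy-8,13-dioxo-14,15,17-trinorlabdan-19-oate (both C9 epimers) | O=C1CC[C@@H]2[C@](C)(C[C@@H](O)C[C@]2(C)C(=O)OC)C1CCC(C)=O | intermediate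
19 | trimethyl phosphonoacetate | COC(=O)CP(=O)(OC)OC | starting material
20 | dimethyl (13E)-2α-hydroxy-8-oxo-17-norlabd-13-ene-15,19-dioate (both C9 epimers) | O=C1CC[C@@H]2[C@](C)(C[C@@H](O)C[C@]2(C)C(=O)OC)C1CC/C(C)=C/C(=O)OC | intermediate
21 | dimethyl (13E)-2α-hydroxy-8-oxo-17-norlabd-13-ene-15,19-dioate (9α-H) | O=C1CC[C@@H]2[C@](C)(C[C@@H](O)C[C@]2(C)C(=O)OC)[C@H]1CC/C(C)=C/C(=O)OC | intermediate
22 | dimethyl (13E)-2α-hydroxylabda-8(17),13-diene-15,19-dioate | C=C1CC[C@@H]2[C@](C)(C[C@@H](O)C[C@]2(C)C(=O)OC)[C@H]1CC/C(C)=C/C(=O)OC | intermediate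
23 | (13E)-2α-hydroxylabda-8(17),13-diene-15,19-dioic acid (hypoxyterpoid A) | C=C1CC[C@@H]2[C@](C)(C[C@@H](O)C[C@]2(C)C(=O)O)[C@H]1CC/C(C)=C/C(=O)O | target

Total steps: 12. Longest linear sequence: 12 steps (1 to 23).

Steps most likely to fail

Step 3 (allylic oxidation). The radical hydrogen abstraction may lose site selectivity (attack at the tertiary C5–H or at the C20 methyl) or over-oxidise. The fallback sets out from 5 and comes back at 6. Epoxidation of the only olefin with 3-chloroperbenzoic acid (CH2Cl2, NaHCO3) gives methyl 2-[(1S)-2,3-epoxy-2-methylcyclohexyl]acetate F1. Opening at the secondary C9 with NaSePh (from PhSeSePh and NaBH4, EtOH) gives the hydroxy selenide F2. Oxidation with H2O2 lets the selenoxide eliminate toward C8, the only β-hydrogen-bearing carbon, to give the tertiary allylic alcohol F3. Babler–Dauben oxidative 1,3-transposition with [C5H5NH][CrO3Cl] (CH2Cl2) then moves oxygen to C8 and gives enone 6.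

Step 8 (hydroboration). Chemoselectivity may be lost if borane also adds to the enol silyl ether, and regiocontrol between C1 and C2 may be poor. The fallback sets out from 14 and comes back at 18. The enol silyl ether is used up first: Mukaiyama–Michael addition of 14 to methyl vinyl ketone 17 (BF3·OEt2, i-PrOH) gives methyl 8,13-dioxo-14,15,17-trinorlabd-1-en-19-oate F4. Ketalisation with 1,2-bis(trimethylsilyloxy)ethane and catalytic Me3SiOTf gives the bis(ethylene ketal) F5. BH3·THF then gives the 2α-borane F6, and NaOH/H2O2 gives the 2α-alcohol F7. Pyridinium p-toluenesulfonate in wet acetone removes both ketals and gives 18.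

Step 10 (olefination and C9 equilibration). The thermodynamic bias at C9 may be insufficient, and the base may erode the enoate geometry. The fallback sets out from 20, isolated without the methoxide treatment, and comes back at 21. PhSeCl (EtOAc, cat. HCl) selenenylates the more substituted α-carbon of the C8 ketone to give the C9 phenylselanyl ketone F8. H2O2 oxidation and syn-elimination toward C11 give the Δ9(11)-enone F9. Conjugate reduction with [(Ph3P)CuH]6 in wet benzene then protonates the copper enolate at C9 from the α face, anti to C20, giving 21 under kinetic control.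

Further compounds
F1 | step 3 | methyl 2-[(1S)-2,3-epoxy-2-methylcyclohexyl]acetate (oxirane trans to the acetate arm) | COC(=O)C[C@@H]1CCC[C@H]2O[C@@]12C
F2 | step 3 | methyl 2-[(1S)-2-hydroxy-2-methyl-3-(phenylselanyl)cyclohexyl]acetate (OH trans to the arm, selenium trans to OH) | COC(=O)C[C@@H]1CCC[C@H]([Se]c2ccccc2)[C@@]1(C)O
F3 | step 3 | methyl 2-[(1S)-2-hydroxy-2-methylcyclohex-3-en-1-yl]acetate (OH trans to the arm) | COC(=O)C[C@@H]1CCC=C[C@@]1(C)O
F4 | step 8 | methyl 8,13-dioxo-14,15,17-trinorlabd-1-en-19-oate (both C9 epimers) | O=C1CC[C@@H]2[C@](C)(C=CC[C@]2(C)C(=O)OC)C1CCC(C)=O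
F5 | step 8 | 8,13-bis(ethylene ketal) of F4 | O1CCOC12CC[C@@H]3[C@](C)(C=CC[C@]3(C)C(=O)OC)C2CCC2(C)OCCO2
F6 | step 8 | 2α-boryl derivative of F5 | O1CCOC12CC[C@@H]3[C@](C)(C[C@@H](B)C[C@]3(C)C(=O)OC)C2CCC2(C)OCCO2
F7 | step 8 | 2α-hydroxy 8,13-bis(ethylene ketal) (bis-ketal of 18) | O1CCOC12CC[C@@H]3[C@](C)(C[C@@H](O)C[C@]3(C)C(=O)OC)C2CCC2(C)OCCO2
F8 | step 10 | dimethyl (13E)-2α-hydroxy-8-oxo-9-(phenylselanyl)-17-norlabd-13-ene-15,19-dioate | O=C1CC[C@@H]2[C@](C)(C[C@@H](O)C[C@]2(C)C(=O)OC)C1([Se]c1ccccc1)CC/C(C)=C/C(=O)OC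
F9 | step 10 | dimethyl (13E)-2α-hydroxy-8-oxo-17-norlabda-9(11),13-diene-15,19-dioate | O=C1CC[C@@H]2[C@](C)(C[C@@H](O)C[C@]2(C)C(=O)OC)C1=CC/C(C)=C/C(=O)OC
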